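# Total synthesis of (S)-hopeafuran

## Plan

1. Labels: ring A is the benzofuran (O1, C2, C3, C3a, C4–C7a), ring B the aryl group on C2, and ring C the seven-membered ketone ring. Ring D is the resorcinol ring (C1' on benzofuran C3, C2' on the ring-C CH, oxygen at C3' and C5'), and ring E the 4-hydroxyphenyl group on that CH. CIP analysis of the target gives (S).
2. Enabling feature: the only sp3 carbon, the CH of ring C, carries the para-hydroxyphenyl ring E and is bonded to the ketone carbon held on benzofuran C4. The CH is therefore a latent para-quinone methide terminus, and the C=O is a latent formyl group that a carbene can turn into an acyl anion.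
3. Retrosynthetic cuts, in order: four O–benzyl bonds, then the C(=O)–CH bond of ring C, then the C3–C1' biaryl bond. On one half follow C3–Br, C4–CHO and the furan O1–C2 and C3a–C3 bonds; on the other half C1'–B, CH–S and CH–ring E.
4. Forward: the furan ring forms first, by Sonogashira coupling and 5-endo-dig closure on a symmetric iodoresorcinol. C4–OH becomes C4–CHO through the triflate, the methyl ethers are exchanged for benzyl while the material is achiral, and C3 is brominated. The ring D/E sulfone boronate takes four steps, a Suzuki coupling joins the halves, and ring C closes last.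
5. Stereochemistry: the single stereocentre comes from a chiral aminoindanol-derived triazolium carbene in the ring-C closure, the racemic sulfone converging through a planar quinone methide. Only a neutral hydrogenolysis follows, so the enolisable α,α-diaryl ketone meets neither base nor Lewis acid.

Key step: step 14

Assumption: the sense of induction of the aminoindanol triazolium salt cannot be derived from precedent for this new ring closure. Both enantiomers of the salt are equally available, and the one that delivers the (S)-ketone is fixed in a first run.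

## Route

Step 1
Reactants: 1 5-methoxyresorcinol
Product: 2 2-iodo-5-methoxybenzene-1,3-diol
Conditions: I2 (1.0 equiv), NaHCO3, H2O/THF, 0 °C to rt
Reagents that add atoms: iodine, [I][I]
Why: Electrophilic aromatic iodination through the phenolate in aqueous bicarbonate goes, for resorcinol and 5-alkylresorcinols, to the carbon flanked by both hydroxyl groups, and should likewise place iodine at C2 here.

Step 2
Reactants: 2 2-iodo-5-methoxybenzene-1,3-diol; 3 4-ethynylanisole
Product: 5 6-methoxy-2-(4-methoxyphenyl)-1-benzofuran-4-ol, via alkynylresorcinol 4 (not isolated)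
Conditions: PdCl2(PPh3)2 (3 mol %), CuI (5 mol %), Et3N, DMF, 60 °C
Reagents that add atoms: none
Why: Sonogashira coupling followed in the same pot by 5-endo-dig hydroalkoxylation of the ortho-alkynylphenol is the standard 2-arylbenzofuran synthesis, and because the two hydroxyl groups of 4 are equivalent only one benzofuran can form, leaving the other hydroxyl at C4.

Step 3
Reactants: 5 6-methoxy-2-(4-methoxyphenyl)-1-benzofuran-4-ol
Product: 6 6-methoxy-2-(4-methoxyphenyl)-1-benzofuran-4-yl trifluoromethanesulfonate
Conditions: Tf2O, pyridine, CH2Cl2, 0 °C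
Reagents that add atoms: trifluoromethanesulfonic anhydride, O=S(=O)(OS(=O)(=O)C(F)(F)F)C(F)(F)F
Why: O-Sulfonylation of the only free phenol is routine and turns the C4–O bond into a leaving group for palladium.

Step 4
Reactants: 6 6-methoxy-2-(4-methoxyphenyl)-1-benzofuran-4-yl trifluoromethanesulfonate
Product: 7 6-methoxy-2-(4-methoxyphenyl)-1-benzofuran-4-carbaldehyde
Conditions: Pd(OAc)2 (5 mol %), dppp, CO (1 atm), Et3SiH, Et3N, DMF, 70 °C
Reagents that add atoms: carbon monoxide, [C-]#[O+]
Why: In this palladium-catalysed reductive carbonylation of an aryl triflate, oxidative addition, CO insertion and hydride delivery from the silane to the acylpalladium species give the aldehyde, while the methyl ethers and the furan are inert.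

Step 5
Reactants: 7 6-methoxy-2-(4-methoxyphenyl)-1-benzofuran-4-carbaldehyde
Product: 8 6-hydroxy-2-(4-hydroxyphenyl)-1-benzofuran-4-carbaldehyde
Conditions: BBr3 (4 equiv), CH2Cl2, −78 °C to rt; then H2O
Reagents that add atoms: none
Why: BBr3 cleavage of aryl methyl ethers is placed here, on achiral material, so that no Lewis acid is needed once the stereocentre exists, and formyl groups of methoxybenzaldehydes come through this reagent after aqueous work-up.

Step 6
Reactants: 8 6-hydroxy-2-(4-hydroxyphenyl)-1-benzofuran-4-carbaldehyde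
Product: 9 6-(benzyloxy)-2-[4-(benzyloxy)phenyl]-1-benzofuran-4-carbaldehyde
Conditions: BnBr (2.4 equiv), K2CO3, DMF, rt to 50 °C
Reagents that add atoms: benzyl bromide, BrCc1ccccc1
Why: Williamson etherification of both phenols installs groups that tolerate every later step and leave at the end under neutral hydrogenolysis.

Step 7
Reactants: 9 6-(benzyloxy)-2-[4-(benzyloxy)phenyl]-1-benzofuran-4-carbaldehyde
Product: 10 6-(benzyloxy)-2-[4-(benzyloxy)phenyl]-3-bromo-1-benzofuran-4-carbaldehyde
Conditions: NBS (1.05 equiv), DMF, 0 °C, dark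
Reagents that add atoms: N-bromosuccinimide, O=C1CCC(=O)N1Br
Why: Electrophilic aromatic bromination should go to C3, the enol-ether-like furan carbon activated by O1 and ring B, because C5 and C7 lie ortho and para to the formyl group and the ionic, dark conditions spare the benzylic CH2 groups.

Step 8
Reactants: 11 1,3-bis(benzyloxy)-5-bromobenzene
Product: 13 2,4-bis(benzyloxy)-6-bromobenzaldehyde, via aryl iminium salt 12 (not isolated)
Conditions: POCl3, DMF, 0 to 80 °C; then H2O
Reagents that add atoms: N,N-dimethylformamide, CN(C)C=O; water, O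
Why: Vilsmeier–Haack formylation attacks the carbon para to one benzyloxy group and ortho to the other (next to bromine), as is known for the dimethoxy analogue, rather than the more crowded carbon between the two ethers, and water then hydrolyses 12.

Step 9
Reactants: 13 2,4-bis(benzyloxy)-6-bromobenzaldehyde; 14 (4-bromophenoxy)(tert-butyl)dimethylsilane
Product: 16 rac-[2,4-bis(benzyloxy)-6-bromophenyl]{4-[(tert-butyldimethylsilyl)oxy]phenyl}methanol, via aryl Grignard reagent 15 (not isolated)
Conditions: 14, Mg, THF, 40 °C; then 13, THF, 0 °C; aq NH4Cl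
Reagents that add atoms: none
Why: In this Grignard addition to a non-enolisable aldehyde, the aryl bromide of 13 does not exchange at 0 °C, and the carbinol centre is formed racemic on purpose because it is erased in step 14.

Step 10
Reactants: 16 rac-[2,4-bis(benzyloxy)-6-bromophenyl]{4-[(tert-butyldimethylsilyl)oxy]phenyl}methanol
Product: 17 rac-1,5-bis(benzyloxy)-3-bromo-2-[{4-[(tert-butyldimethylsilyl)oxy]phenyl}(4-methylbenzenesulfonyl)methyl]benzene
Conditions: p-TolSO2H (1.3 equiv), CH2Cl2, rt
Reagents that add atoms: 4-methylbenzenesulfinic acid, Cc1ccc(cc1)S(=O)O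
Why: In this SN1 substitution of an electron-rich benzhydrol, the sulfinic acid itself ionises the alcohol to a cation stabilised by three oxygen donors, reversible capture ends at sulfur to give the thermodynamically preferred sulfone, and the aryl silyl ether is stable to this mild acid.

Step 11
Reactants: 17 rac-1,5-bis(benzyloxy)-3-bromo-2-[{4-[(tert-butyldimethylsilyl)oxy]phenyl}(4-methylbenzenesulfonyl)methyl]benzene
Product: 18 rac-2-{3,5-bis(benzyloxy)-2-[{4-[(tert-butyldimethylsilyl)oxy]phenyl}(4-methylbenzenesulfonyl)methyl]phenyl}-4,4,5,5-tetramethyl-1,3,2-dioxaborolane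
Conditions: B2pin2, Pd2(dba)3 (2 mol %), XPhos, KOAc, 1,4-dioxane, 100 °C
Reagents that add atoms: bis(pinacolato)diboron, CC1(C)OB(OC1(C)C)B1OC(C)(C)C(C)(C)O1
Why: Miyaura borylation with a bulky biarylphosphine copes with ortho-substituted electron-rich bromides, and KOAc is too weak to touch the sulfone C–H or the silyl ether.

Step 12
Reactants: 10 6-(benzyloxy)-2-[4-(benzyloxy)phenyl]-3-bromo-1-benzofuran-4-carbaldehyde; 18 the pinacol boronate of step 11
Product: 19 rac-6-(benzyloxy)-2-[4-(benzyloxy)phenyl]-3-{3,5-bis(benzyloxy)-2-[{4-[(tert-butyldimethylsilyl)oxy]phenyl}(4-methylbenzenesulfonyl)methyl]phenyl}-1-benzofuran-4-carbaldehyde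
Conditions: Pd2(dba)3 (3 mol %), SPhos, K3PO4, toluene/H2O (10:1), 90 °C
Reagents that add atoms: none
Why: Suzuki–Miyaura coupling with SPhos is the established way to tri-ortho-substituted biaryls, boron sits meta to both benzyloxy groups (which slows protodeboronation), and the silyl cap keeps the sulfone from eliminating under K3PO4.

Step 13
Reactants: 19 the silyl-protected biaryl sulfone aldehyde of step 12
Product: 20 rac-6-(benzyloxy)-2-[4-(benzyloxy)phenyl]-3-{3,5-bis(benzyloxy)-2-[(4-hydroxyphenyl)(4-methylbenzenesulfonyl)methyl]phenyl}-1-benzofuran-4-carbaldehyde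
Conditions: HF·pyridine, THF, 0 °C to rt; pH 7 buffer work-up
Reagents that add atoms: none
Why: Fluoride-induced cleavage of the aryl silyl ether in an acidic fluoride medium frees the ring-E phenol without forming the phenolate, so sulfinate is not expelled before step 14.

Step 14
Reactants: 20 the free-phenol sulfone aldehyde of step 13
Product: 22 (S)-tetra-O-benzylhopeafuran (ring C closed; benzyl ethers at ring A C6–O, ring B C4–O, ring D C3'–O and C5'–O; ring-E phenol free), via para-quinone methide aldehyde 21 (not isolated)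
Conditions: cis-2-(pentafluorophenyl)-5a,10b-dihydro-4H,6H-indeno[2,1-b][1,2,4]triazolo[4,3-d][1,4]oxazin-2-ium tetrafluoroborate (20 mol %, whichever enantiomer leads to (S)-22), CsOAc (1.5 equiv), 4 Å MS, degassed toluene, 0 °C to rt
Reagents that add atoms: none
Why: Proposed new method: CsOAc frees a trace of the carbene, which adds to the C4 formyl group and after proton transfer gives the Breslow enaminol, while the same weak base takes the ring-E phenol proton so that toluenesulfinate leaves and para-quinone methide 21 appears only in a low, sulfinate-buffered concentration. The enaminol carbon then attacks the exocyclic methide carbon in the 1,6-sense, ring E rearomatises to the phenolate and collapse of the tetrahedral adduct gives the ketone and returns the carbene; the closest known reaction types are the carbene-catalysed intermolecular 1,6-acylation of stable para-quinone methides by aromatic aldehydes and the asymmetric intramolecular Stetter reaction, neither of which has been shown for a ring closure onto a transient, unhindered quinone methide. Ring C closes in the 7-exo-trig mode, and the C3–C1' bond keeps the formyl carbon and the methide carbon within bonding distance. The single new stereocentre is set by the catalyst alone: the indane wall of the aminoindanol backbone shields one face of the enaminol so that only one prochiral face of the planar methide can be reached, and since the sulfone stereocentre is erased in 21 and the biaryl axis, which ends on a five-membered ring, should rotate freely at room temperature, both enantiomers of 20 should funnel into (S)-22. Chemoselectivity for ring closure over benzoin coupling, carbene capture by 21 or water addition rests on the peri-crowded aldehyde, on intramolecularity, on the reversibility of sulfinate and carbene addition to 21 and on the molecular sieves. Survival of the configuration rests on the acetate/acetic acid buffer and on the flanking C3' benzyloxy group, which should force ring E pseudo-axial, turn the C–H bond towards the carbonyl plane and so slow enolisation.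

Step 15
Reactants: 22 (S)-tetra-O-benzylhopeafuran
Product: 23 (S)-hopeafuran
Conditions: H2 (1 atm), Pd/C (10 wt %), EtOAc/THF, rt
Reagents that add atoms: none
Why: Catalytic hydrogenolysis of aryl benzyl ethers runs in neutral medium at room temperature, so the α,α-diaryl ketone has no pathway to enolise, and the hindered ring-C ketone and the tetrasubstituted furan bond should be reduced far more slowly than the O-benzyl bonds are cleaved.

## Compound list

1 | 5-methoxyresorcinol | COc1cc(O)cc(O)c1 | starting material
2 | 2-iodo-5-methoxybenzene-1,3-diol | COc1cc(O)c(I)c(O)c1 | intermediate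
3 | 4-ethynylanisole | COc1ccc(C#C)cc1 | starting material
4 | 5-methoxy-2-[(4-methoxyphenyl)ethynyl]benzene-1,3-diol (not isolated) | COc1ccc(cc1)C#Cc1c(O)cc(OC)cc1O | intermediate
5 | 6-methoxy-2-(4-methoxyphenyl)-1-benzofuran-4-ol | COc1ccc(cc1)-c1cc2c(O)cc(OC)cc2o1 | intermediate
6 | 6-methoxy-2-(4-methoxyphenyl)-1-benzofuran-4-yl trifluoromethanesulfonate | COc1ccc(cc1)-c1cc2c(OS(=O)(=O)C(F)(F)F)cc(OC)cc2o1 | intermediate
7 | 6-methoxy-2-(4-methoxyphenyl)-1-benzofuran-4-carbaldehyde | COc1ccc(cc1)-c1cc2c(C=O)cc(OC)cc2o1 | intermediate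
8 | 6-hydroxy-2-(4-hydroxyphenyl)-1-benzofuran-4-carbaldehyde | Oc1ccc(cc1)-c1cc2c(C=O)cc(O)cc2o1 | intermediate
9 | 6-(benzyloxy)-2-[4-(benzyloxy)phenyl]-1-benzofuran-4-carbaldehyde | O=Cc1cc(OCc2ccccc2)cc2oc(cc12)-c1ccc(OCc2ccccc2)cc1 | intermediate
10 | 6-(benzyloxy)-2-[4-(benzyloxy)phenyl]-3-bromo-1-benzofuran-4-carbaldehyde | O=Cc1cc(OCc2ccccc2)cc2oc(-c3ccc(OCc4ccccc4)cc3)c(Br)c12 | intermediate
11 | 1,3-bis(benzyloxy)-5-bromobenzene | Brc1cc(OCc2ccccc2)cc(OCc2ccccc2)c1 | starting material
12 | N-{[2,4-bis(benzyloxy)-6-bromophenyl]methylidene}-N-methylmethanaminium dichlorophosphate (not isolated) | C[N+](C)=Cc1c(Br)cc(OCc2ccccc2)cc1OCc1ccccc1.[O-]P(Cl)(Cl)=O | intermediate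
13 | 2,4-bis(benzyloxy)-6-bromobenzaldehyde | O=Cc1c(Br)cc(OCc2ccccc2)cc1OCc1ccccc1 | intermediate
14 | (4-bromophenoxy)(tert-butyl)dimethylsilane | CC(C)(C)[Si](C)(C)Oc1ccc(Br)cc1 | starting material
15 | {4-[(tert-butyldimethylsilyl)oxy]phenyl}magnesium bromide (not isolated) | CC(C)(C)[Si](C)(C)Oc1ccc([Mg]Br)cc1 | intermediate
16 | rac-[2,4-bis(benzyloxy)-6-bromophenyl]{4-[(tert-butyldimethylsilyl)oxy]phenyl}methanol | OC(c1ccc(O[Si](C)(C)C(C)(C)C)cc1)c1c(Br)cc(OCc2ccccc2)cc1OCc1ccccc1 | intermediate
17 | rac-1,5-bis(benzyloxy)-3-bromo-2-[{4-[(tert-butyldimethylsilyl)oxy]phenyl}(4-methylbenzenesulfonyl)methyl]benzene | Cc1ccc(cc1)S(=O)(=O)C(c1ccc(O[Si](C)(C)C(C)(C)C)cc1)c1c(Br)cc(OCc2ccccc2)cc1OCc1ccccc1 | intermediate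
18 | rac-2-{3,5-bis(benzyloxy)-2-[{4-[(tert-butyldimethylsilyl)oxy]phenyl}(4-methylbenzenesulfonyl)methyl]phenyl}-4,4,5,5-tetramethyl-1,3,2-dioxaborolane | Cc1ccc(cc1)S(=O)(=O)C(c1ccc(O[Si](C)(C)C(C)(C)C)cc1)c1c(cc(OCc2ccccc2)cc1OCc1ccccc1)B1OC(C)(C)C(C)(C)O1 | intermediate
19 | rac-6-(benzyloxy)-2-[4-(benzyloxy)phenyl]-3-{3,5-bis(benzyloxy)-2-[{4-[(tert-butyldimethylsilyl)oxy]phenyl}(4-methylbenzenesulfonyl)methyl]phenyl}-1-benzofuran-4-carbaldehyde (rotamers about C3–C1' possible) | O=Cc1cc(OCc2ccccc2)cc2oc(-c3ccc(OCc4ccccc4)cc3)c(c12)-c1cc(OCc2ccccc2)cc(OCc2ccccc2)c1C(c1ccc(O[Si](C)(C)C(C)(C)C)cc1)S(=O)(=O)c1ccc(C)cc1 | intermediate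
20 | rac-6-(benzyloxy)-2-[4-(benzyloxy)phenyl]-3-{3,5-bis(benzyloxy)-2-[(4-hydroxyphenyl)(4-methylbenzenesulfonyl)methyl]phenyl}-1-benzofuran-4-carbaldehyde | O=Cc1cc(OCc2ccccc2)cc2oc(-c3ccc(OCc4ccccc4)cc3)c(c12)-c1cc(OCc2ccccc2)cc(OCc2ccccc2)c1C(c1ccc(O)cc1)S(=O)(=O)c1ccc(C)cc1 | intermediate
21 | 6-(benzyloxy)-2-[4-(benzyloxy)phenyl]-3-{3,5-bis(benzyloxy)-2-[(4-oxocyclohexa-2,5-dien-1-ylidene)methyl]phenyl}-1-benzofuran-4-carbaldehyde (not isolated) | O=Cc1cc(OCc2ccccc2)cc2oc(-c3ccc(OCc4ccccc4)cc3)c(c12)-c1cc(OCc2ccccc2)cc(OCc2ccccc2)c1C=C1C=CC(=O)C=C1 | intermediate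
22 | (S)-tetra-O-benzylhopeafuran, ring-E phenol free | O=C1c2cc(OCc3ccccc3)cc3oc(-c4ccc(OCc5ccccc5)cc4)c(c23)-c2cc(OCc3ccccc3)cc(OCc3ccccc3)c2[C@@H]1c1ccc(O)cc1 | intermediate
23 | (S)-hopeafuran | O=C1c2cc(O)cc3oc(-c4ccc(O)cc4)c(c23)-c2cc(O)cc(O)c2[C@@H]1c1ccc(O)cc1 | target

## Step count and risks

Total step count: 15.
Longest linear sequence: 11 steps (steps 1–7, then 12–15). The ring D/E branch contributes steps 8–11.

**Step 14 (riskiest).** Several processes may defeat it.
- The carbene may add too slowly to the peri-crowded aldehyde.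
- The quinone methide may capture the carbene, acetate or water irreversibly.
- Facial discrimination across a forming seven-membered ring may be weak.
- The configuration may erode by enolisation during a long reaction.

The fallback uses known chemistry and closes ring C at its other benzylic bond; it sets out from bromide 10. Suzuki–Miyaura coupling with commercial 3,5-bis(benzyloxy)phenylboronic acid (Pd2(dba)3, SPhos, K3PO4) gives 6-(benzyloxy)-2-[4-(benzyloxy)phenyl]-3-[3,5-bis(benzyloxy)phenyl]-1-benzofuran-4-carbaldehyde F1. Horner–Wadsworth–Emmons olefination with diethyl [4-(benzyloxy)benzyl]phosphonate and NaH gives the (E)-stilbene F2.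

Shi epoxidation follows, with KHSO5 (as Oxone), K2CO3 buffer and 1,2:4,5-di-O-isopropylidene-β-L-erythro-2,3-hexodiulo-2,6-pyranose. That ketone enantiomer is chosen by analogy with trans-stilbene, and its bulky dioxirane should prefer the disubstituted alkene over the tetrasubstituted furan bond. The product is the (S,S)-trans-epoxide F3.

BF3·OEt2 in CH2Cl2 at −78 °C then triggers an intramolecular Friedel–Crafts opening at the ring-E benzylic carbon by C2' of ring D, giving the trans-alcohol F4. Its retained carbinol centre dictates the CH configuration, whether the opening is invertive or passes through a cation that closes trans. Dess–Martin oxidation buffered with NaHCO3 gives (S)-penta-O-benzylhopeafuran F5. Hydrogenolysis under the conditions of step 15 comes back to the route at 23.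

**Step 12.** Transmetalation between two crowded partners may be slow enough for side processes to take over.
- The boronate may undergo protodeboronation.
- The silyl group may be lost, followed by base-induced sulfinate elimination.
- Zerovalent palladium may insert into the benzylic C–S bond.

The fallback sets out from carbinol 16 and keeps the sulfone out of all palladium chemistry. Bromine–lithium exchange on the lithium alkoxide of 16 (n-BuLi, 2.2 equiv, THF, −78 °C), B(OiPr)3 and aqueous NH4Cl give 4,6-bis(benzyloxy)-3-{4-[(tert-butyldimethylsilyl)oxy]phenyl}-1,3-dihydro-2,1-benzoxaborol-1-ol F6, a compact cyclic boronic half-ester. Its Suzuki coupling with 10 (Pd2(dba)3, SPhos, K3PO4) gives the biaryl carbinol aldehyde F7. Treatment with p-TolSO2H as in step 10 comes back to the route at 19.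

**Step 1.** Iodination may compete at the carbon between hydroxyl and methoxy, or a second iodination may occur, which would misplace the later C4 and C6 substituents.

The fallback sets out from 1 and replaces electrophilic substitution by directed ortho-metalation. MOMCl and iPr2NEt give 1-methoxy-3,5-bis(methoxymethoxy)benzene F8. n-BuLi in THF at 0 °C lithiates the carbon between the two stronger directing acetal groups, and I2 gives 2-iodo-5-methoxy-1,3-bis(methoxymethoxy)benzene F9. HCl in MeOH removes both acetals and comes back to the route at 2.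

## Further compounds

F1 | step 14 | 6-(benzyloxy)-2-[4-(benzyloxy)phenyl]-3-[3,5-bis(benzyloxy)phenyl]-1-benzofuran-4-carbaldehyde | O=Cc1cc(OCc2ccccc2)cc2oc(-c3ccc(OCc4ccccc4)cc3)c(c12)-c1cc(OCc2ccccc2)cc(OCc2ccccc2)c1
F2 | step 14 | 6-(benzyloxy)-2-[4-(benzyloxy)phenyl]-3-[3,5-bis(benzyloxy)phenyl]-4-{(E)-2-[4-(benzyloxy)phenyl]ethenyl}-1-benzofuran | c1ccc(COc2ccc(/C=C/c3cc(OCc4ccccc4)cc4oc(-c5ccc(OCc6ccccc6)cc5)c(c34)-c3cc(OCc4ccccc4)cc(OCc4ccccc4)c3)cc2)cc1
F3 | step 14 | (S,S)-trans-epoxide of F2 | c1ccc(COc2ccc([C@@H]3O[C@H]3c3cc(OCc4ccccc4)cc4oc(-c5ccc(OCc6ccccc6)cc5)c(c34)-c3cc(OCc4ccccc4)cc(OCc4ccccc4)c3)cc2)cc1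
F4 | step 14 | ring-C alcohol, penta-O-benzyl (carbinol carbon R, CH carbon S, hydroxyl and ring E trans) | O[C@H]1c2cc(OCc3ccccc3)cc3oc(-c4ccc(OCc5ccccc5)cc4)c(c23)-c2cc(OCc3ccccc3)cc(OCc3ccccc3)c2[C@@H]1c1ccc(OCc2ccccc2)cc1
F5 | step 14 | (S)-penta-O-benzylhopeafuran | O=C1c2cc(OCc3ccccc3)cc3oc(-c4ccc(OCc5ccccc5)cc4)c(c23)-c2cc(OCc3ccccc3)cc(OCc3ccccc3)c2[C@@H]1c1ccc(OCc2ccccc2)cc1
F6 | step 12 | rac-4,6-bis(benzyloxy)-3-{4-[(tert-butyldimethylsilyl)oxy]phenyl}-1,3-dihydro-2,1-benzoxaborol-1-ol | OB1OC(c2ccc(O[Si](C)(C)C(C)(C)C)cc2)c2c1cc(OCc1ccccc1)cc2OCc1ccccc1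
F7 | step 12 | rac-6-(benzyloxy)-2-[4-(benzyloxy)phenyl]-3-{3,5-bis(benzyloxy)-2-[{4-[(tert-butyldimethylsilyl)oxy]phenyl}(hydroxy)methyl]phenyl}-1-benzofuran-4-carbaldehyde | O=Cc1cc(OCc2ccccc2)cc2oc(-c3ccc(OCc4ccccc4)cc3)c(c12)-c1cc(OCc2ccccc2)cc(OCc2ccccc2)c1C(O)c1ccc(O[Si](C)(C)C(C)(C)C)cc1
F8 | step 1 | 1-methoxy-3,5-bis(methoxymethoxy)benzene | COCOc1cc(OC)cc(OCOC)c1
F9 | step 1 | 2-iodo-5-methoxy-1,3-bis(methoxymethoxy)benzene | COCOc1cc(OC)cc(OCOC)c1I
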